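All runs are calculated for substances that don't exist; scatter was added.

- Late in the south and north-east runs I read the fall of starting material as a pseudo-first-order tail, in south from 5.8 % to 2.6 % over 10.0 min. Averaged over both runs, this gives 0.0780 min⁻¹, the tail constant: the share of what remains that is used per minute by an awake charge of 0.13 mM.
- I draw the flask backwards from there, taking it midway between those two runs. The remainder halves every 8.89 min on the tail, and target runs towards the whole charge.
- Between 12.0 min and 25.0 min the two runs climb on average by 0.0356 min⁻¹ of the charge. I let the tail take over from this straight stretch when the remainder is 45.6 %, so by that knee target stands above starting material.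
- I put the flask at 26.1 % target at 12.0 min, midway between those runs, so its mean rate up to then is slower than the straight stretch: a lag.

| flask | starting material | second substrate | precatalyst | remark |
|---|---|---|---|---|
| south | 0.26 M | 0.13 M | 0.13 mM | run made earlier |
| north-east | 0.26 M | 0.52 M | 0.13 mM | run made earlier |
| east | 0.26 M | 0.26 M | 0.26 mM | run made earlier |
| flask | 0.26 M | 0.260 M | 0.13 mM |  |

| run | time / min | target / % | starting material / % |
|---|---|---|---|
| south | 12.0 | 30.8 | 69.6 |
| south | 25.0 | 74.9 | 23.5 |
| south | 40.0 | 93.9 | 5.8 |
| south | 50.0 | 99.2 | 2.6 |
| north-east | 12.0 | 21.3 | 80.5 |
| north-east | 25.0 | 69.8 | 31.2 |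
| north-east | 40.0 | 93.0 | 6.4 |
| north-east | 50.0 | 96.5 | 3.0 |
| east | 4.00 | 6.1 | 94.0 |
| east | 8.00 | 27.5 | 71.7 |
| east | 20.0 | 87.2 | 12.3 |
| east | 50.0 | 99.3 | 0 |

(scatter of a reading: 1 percentage point)

- percentages count the starting material that a species holds: one resting dimer counts as two
- steps thought possible: catalyst intermediate B -> free catalyst + second product; starting material + free catalyst <-> catalyst intermediate A; precatalyst -> free catalyst; catalyst intermediate A -> free catalyst + target; 2 catalyst intermediate A <-> resting dimer; second substrate + free catalyst <-> catalyst intermediate B

- factor on the rate of making target when 20 % of the starting material are converted if second substrate is charged twice over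
- factor on the rate when 20 % of the starting material are converted if precatalyst is charged at 0.012 mM instead

- That estimate already lies past the mark, and I take the straight slope as the flask's rate there. With 0.012 mM of precatalyst, I scale the tail constant by the charge and apply it to the remaining fraction, which gives a factor of 0.162. I reckon that the flask with the lower charge reaches the mark after about 34.7 min, and I take its catalyst as awake by then.
- From the south to the north-east run second substrate goes from 0.13 M to 0.52 M, so for doubled second substrate I take the root of the north-east to south ratio of target at 12.0 min, 0.832.
- The forecast says 0.87 and 0.27, holding the “rate roughly proportional to the square root of catalyst”; my factor for the lower charge is smaller.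
- The simulation gives 0.948 and 0.140.

    catalyst intermediate B → free catalyst + second product (k = 1330 min⁻¹)
    starting material + free catalyst ⇌ catalyst intermediate A (K = 3.35 L mol⁻¹, k = 1430 L mol⁻¹ min⁻¹)
    precatalyst → free catalyst (k = 0.107 min⁻¹)
    catalyst intermediate A → free catalyst + target (k = 621 min⁻¹)
    2 catalyst intermediate A ⇌ resting dimer (K = 11100 L mol⁻¹, k = 1000 L mol⁻¹ min⁻¹)
    second substrate + free catalyst ⇌ catalyst intermediate B (K = 22.0 L mol⁻¹, k = 8250 L mol⁻¹ min⁻¹)

- At 40.0 min in the flask, free catalyst has a half-life of 1.9 s by its forward passing into catalyst intermediate A, far shorter than the tail half-life of 8.89 min read from the south and north-east runs. At that time it is made 1.00 times as fast as it is used up, each step taken net, and stands as the resting state at 95.5 % of the catalyst, with catalyst intermediate A at 2.03 %. In the second flask, charged with 0.012 mM of precatalyst, the scaled tail constant gave 0.162 and the simulated factor is 0.140.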